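## Structural features

1. The target is a 2,3-dihydrobenzofuran. Benzene ring A is fused through C3a–C7a to the five-membered ring B (O1, C2, C3).
2. C2 carries a 1-(methoxycarbonyl)vinyl group, Cα(=CH2)CO2Me. C3 carries an acetoxy group. C5, para to O1, carries a 1-(tigloyloxy)ethyl chain (carbinol carbon C1′).
3. C2 (S) and C3 (S) are neighbours and their substituents are cis, the more crowded arrangement. C1′ (S) is insulated from them by ring A and has to be set on its own.
4. The molecule is fragile in four ways.
   - C2–H stands anti to the benzylic C3–OAc, so base removes acetic acid and aromatises ring B.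
   - O1 is an allylic leaving group for SN2′ attack of nucleophiles on the acrylate.
   - A free C3–OH lies next to the cis ester and can lactonise.
   - The C1′ ester is p-alkoxybenzylic and ionises in acid.
5. A ketone at C3 is no safe relay. The C2–H between ketone, O1 and acrylate would let the Cα=CH2 bond slip into conjugation.
6. The real difficulty is to create the cis C2/C3 pair of ring B with the acrylate already in place, under near-neutral conditions and in one absolute sense.
7. The key step exploits the atom sequence CH2=Cα–C2–C3–O, which is the retron of an allyl transfer with transposition. C2 is the γ-carbon of a 2-(methoxycarbonyl)allyl metal that already bears O1. C3 is a formyl carbon ortho to O1 on ring A.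
8. Ring B is flat and benzo-fused. A metal that bridges the C3 oxygen and the CH2 terminus while C2–C3 forms can therefore only deliver the cis pair.

## Logic of the disconnections

**13 ⇒ 11 + 12.**
- Cut: the acyl–oxygen bond of the C1′ ester.
- Reason: this p-alkoxybenzylic ester is the most ionisable group and plays no part in the core problem, so it goes on last.
- Gain: five carbons and one alkene leave the molecule in a convergent way.
- Demand: acylation must leave the C1′–O bond intact and must use no base able to expel the C3 acetate or to open ring B at O1.

**11 ⇒ 10.**
- Cut: the C1′–H bond (carbinol back to aryl methyl ketone).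
- Reason: C1′ feels nothing of ring B, so only reagent control can set it, and an aryl methyl ketone is the best substrate class for that. The acetyl group is also inert in all earlier steps and makes the phenol of 4 acidic.
- Gain: one stereocentre is removed.
- Demand: hydride must go to the ketone only, in the presence of an acrylate and two esters.

**10 ⇒ 9.**
- Cut: the acetyl–oxygen bond at C3.
- Reason: the acetate is the trigger for aromatisation and should exist for as few steps as possible.
- Gain: small, but it exposes the homoallylic alcohol retron.
- Demand: acetylation must be faster than attack of the C3–OH on the cis ester.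

**9 ⇒ 6 (through 8 and 7), the key disconnection.**
- Cut: the C2–C3 bond, with shift of the alkene from Cα=CH2 to C2=Cα and placement of a metal, then bromine, on the CH2.
- In one sentence: ring B is closed by an enantioselective chromium-catalysed SE2′ attack of the O1-bearing γ-carbon of the allyl bromide in 6 on its own ortho formyl group. That sentence does not fit the C–O closures or the ketone reduction that would be drawn first.
- Reason: this is the only cut that clears both ring stereocentres together, and it turns the labile acrylate/allylic ether into a robust vinylogous carbonate.
- Gain: one ring and two stereocentres disappear, and 6 is achiral.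
- Demand: a closed transition state (for cis), a chiral ligand on the metal (for the absolute sense), and preference for the aldehyde over the ketone.

**6 ⇒ 5.**
- Cut: the C–Br bond.
- Reason: the allyl bromide is too reactive to survive the formation of the O1–C2 bond.
- Gain: a storable alcohol.
- Demand: a neutral bromination that spares the formyl group.

**5 ⇒ 3 + 4.**
- Cut: the O1–C2 bond, made while C2 is still sp2, so no stereochemical question arises.
- Reason: it joins ring A, with both carbonyl groups in place, to the complete four-carbon ester unit.
- Gain: two small fragments.
- Demand: substitution at the vinylic carbon only. This is secured because iodide is the only leaving group β to the transient enolate.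

**3 ⇒ 1 + 2.**
- Cut: the Cα–CH2 bond and the C–I bond.
- Reason: both are formed in one three-component event from bulk chemicals.
- Gain: commercial starting materials.
- Demand: trapping of the iodoallenolate by formaldehyde must be faster than its protonation.

## Other disconnections considered

**Alternative 1: (the first that comes to mind)**
- Cut: the C3–H bond. The carbinol is traced to the benzofuran-3(2H)-one A1.
- Forward key step: hydride delivery anti to the C2 substituent, ideally an asymmetric transfer hydrogenation with dynamic kinetic resolution of the labile C2 centre.
- Grounds for preferring the chosen plan: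
  - The racemisation that a dynamic resolution needs runs through the enol(ate) of A1. The same species can reprotonate at the CH2 terminus to give the fully conjugated ylidene ester A2, a thermodynamic sink from which C2 cannot be recovered.
  - A1 holds two aryl ketones. Both carbinol centres of the target are labelled S, but with respect to the triad oxygen/aryl/alkyl they have opposite spatial sense, so one catalyst cannot set both.
  - The two resulting benzylic alcohols would then have to be told apart for two different acylations.

**Alternative 2:**
- Cut: the O1–C2 alkyl C–O bond.
- Forward key step: closure of the free phenol onto the trans vinyl epoxide A3.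
- Grounds for preferring the chosen plan:
  - Direct opening is endo with respect to the epoxide. The backside trajectory at C2 is out of reach for the ortho oxygen of a trans epoxide, and inversion would lead to the trans series.
  - The closure would therefore have to pass through a π-allyl complex of zerovalent palladium (net retention at C2).
  - That π-allyl unit has an unhindered CH2 terminus, so attack there (seven-membered ring) competes.
  - π–σ–π exchange through the same terminus erases the C2 information.
  - An o-hydroxyaryl epoxide also tends to open at the benzylic C3 with help of the phenol, which endangers C3.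
  - Two separate stereo-defining operations (epoxidation, then closure) replace the single one of the chosen plan.

**Alternative 3:**
- Cut: the O1–C7a aryl C–O bond.
- Forward key step: Sharpless asymmetric dihydroxylation of the styrenyl alkene of diene A4, followed by intramolecular SNAr of the C2 alkoxide on C7a–F. The fluoride is activated by the para acetyl group.
- In its favour: the E-alkene would give the syn diol, which maps correctly onto the cis ring.
- Grounds for preferring the chosen plan:
  - The C3 hydroxyl is γ to the ester and should lactonise in the basic dihydroxylation medium to A5.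
  - SNAr on A5 leads to the cis-fused tricyclic lactone A6.
  - Reopening A6 to a methyl ester calls for methoxide or hydroxide, which add to the exo-methylene lactone and can trigger aromatisation.
  - The plan is longer and places its harshest (basic) steps on the most base-sensitive intermediates.

Key step: step 4

Assumption: the ligand enantiomer is chosen for the Re-face closure in step 4. The sense of induction for a tethered aldehyde cannot be derived with certainty. Compounds 1, 2, 4 and 12 are taken as commercial.

## Steps

Step 1
Reactants: 1 methyl propiolate; 2 paraformaldehyde (formaldehyde source)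
Product: 3 methyl (Z)-2-(hydroxymethyl)-3-iodoprop-2-enoate
Conditions: MgI2 (1.2 equiv), CH2Cl2, 0 °C to rt; then H2O
Reagents that add atoms: magnesium diiodide, [Mg+2].[I-].[I-]
Why: β-Iodo Morita–Baylis–Hillman (halo-aldol) reaction in which iodide adds to the magnesium-activated ynoate and the β-iodoallenolate is hydroxymethylated at Cα by formaldehyde released from 2. The allenolate reacts on the side away from iodine, which should give the Z alkene, whose geometry has no consequence later.

Step 2
Reactants: 3 methyl (Z)-2-(hydroxymethyl)-3-iodoprop-2-enoate; 4 5-acetyl-2-hydroxybenzaldehyde
Product: 5 methyl (E)-3-(4-acetyl-2-formylphenoxy)-2-(hydroxymethyl)prop-2-enoate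
Conditions: DABCO (10 mol %), Et3N (1.2 equiv), MeCN, rt
Reagents that add atoms: none
Why: Nucleophilic vinylic substitution (addition–elimination) through the β-ammonium acrylate formed with DABCO; the phenol of 4 is acidified by two acyl groups and is fully ionised by Et3N, and iodide is the only leaving group β to the transient enolate. Reversible addition of DABCO and phenoxide should let the alkene settle as the more stable E isomer (aryloxy trans to the ester), and any Z isomer is carried along because step 4 is convergent.

Step 3
Reactants: 5 methyl (E)-3-(4-acetyl-2-formylphenoxy)-2-(hydroxymethyl)prop-2-enoate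
Product: 6 methyl (Z)-3-(4-acetyl-2-formylphenoxy)-2-(bromomethyl)prop-2-enoate (same spatial geometry as 5; the descriptor changes because CH2Br outranks CO2Me)
Conditions: NBS (1.3 equiv), Me2S (1.5 equiv), CH2Cl2, −20 to 0 °C
Reagents that add atoms: N-bromosuccinimide, O=C1CCC(=O)N1Br
Why: Corey–Kim bromination in which the hydroxyl is activated on sulfur and displaced by bromide in an SN2 reaction at the primary allylic carbon. The medium is neutral and leaves formyl, acetyl and vinylogous carbonate untouched, whereas CBr4/PPh3 would olefinate the aldehyde.

Step 4
Reactants: 6 methyl (Z)-3-(4-acetyl-2-formylphenoxy)-2-(bromomethyl)prop-2-enoate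
Product: 9 methyl 2-[(2S,3S)-5-acetyl-3-hydroxy-2,3-dihydro-1-benzofuran-2-yl]prop-2-enoate, via allylchromium dichloride 7 (not isolated), via trimethylsilyl ether 8 (not isolated)
Conditions: CrCl2 (10 mol %), twofold-symmetric 1,8-bis(4-isopropyl-4,5-dihydrooxazol-2-yl)-3,6-diphenyl-9H-carbazole (12 mol %, the enantiomer that delivers the 2S,3S alcohol), i-Pr2NEt (30 mol %), Mn powder (3 equiv), TMSCl (2 equiv), THF, rt, 6 added by syringe pump (final 0.01 M); then aq. citric acid, MeOH, 0 °C
Reagents that add atoms: none
Why: This is a catalytic asymmetric Nozaki–Hiyama–Kishi allylation run intramolecularly, in which divalent chromium reduces the C–Br bond of 6 in two one-electron steps to the trivalent allylchromium 7, Mn returns chromium to the divalent state, and TMSCl frees it from the product alkoxide as 8, which also blocks attack of that alkoxide on the ester. Species 7 holds chromium on the unhindered CH2 and transfers the allyl unit with SE2′ transposition through a six-membered cyclic transition state (Cr–O=C3···C2=Cα–CH2), so that the C2–C3 bond, ring B and the Cα=CH2 acrylate arise in the same event. Ring B closes in the 5-exo-trig mode at the formyl carbon, and the C2=Cα bond likewise lies outside the new ring. The relative configuration follows from the bicyclic transition state, because the benzo-fused five-membered ring tolerates only a small torsion about C2–C3 and the chromium bridge can span the carbonyl oxygen and Cα only when both lie on the same face, which is the cis pair. E and Z forms of 6 and 7 converge on this result, since allylchromium species interconvert by 1,3-metal shift and either geometry fits a cis-fused transition state (aryloxy axial or aryl axial). The absolute configuration is set by the twofold-symmetric tridentate ligand on chromium, which has to expose the Re face of the formyl group to C2 (giving 3S and, through the cis constraint, 2S). The closest known reaction types are the chromium-catalysed enantioselective 2-(alkoxycarbonyl)allylation of aromatic aldehydes with 2-(bromomethyl)acrylates and the closure of cyclic ethers by γ-alkoxyallylmetal–aldehyde condensation. The step needs aldehyde over C5-acetyl selectivity (innate to organochromium reagents, and only the ortho formyl group is within reach), γ- over α-attack (five- versus seven-membered ring, the latter requiring chromium on the hindered O-bearing carbon) and cyclisation over dimerisation (slow addition, high dilution).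

Step 5
Reactants: 9 methyl 2-[(2S,3S)-5-acetyl-3-hydroxy-2,3-dihydro-1-benzofuran-2-yl]prop-2-enoate
Product: 10 methyl 2-[(2S,3S)-3-acetoxy-5-acetyl-2,3-dihydro-1-benzofuran-2-yl]prop-2-enoate
Conditions: Ac2O (3 equiv), pyridine (5 equiv), CH2Cl2, 0 °C to rt, on freshly prepared 9
Reagents that add atoms: acetic anhydride, CC(=O)OC(C)=O
Why: Plain O-acetylation in which the C3–O bond is not touched, so C3 keeps its configuration. Pyridine without a stronger nucleophilic catalyst avoids SN2′ opening of ring B at O1 and loss of acetic acid, and prompt use of 9 should outrun lactonisation.

Step 6
Reactants: 10 methyl 2-[(2S,3S)-3-acetoxy-5-acetyl-2,3-dihydro-1-benzofuran-2-yl]prop-2-enoate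
Product: 11 methyl 2-[(2S,3S)-3-acetoxy-5-[(1S)-1-hydroxyethyl]-2,3-dihydro-1-benzofuran-2-yl]prop-2-enoate
Conditions: (R)-Me-CBS oxazaborolidine (15 mol %), catecholborane (1.5 equiv), toluene, −78 to −40 °C; MeOH, then pH 7 buffer
Reagents that add atoms: none
Why: Corey–Bakshi–Shibata reduction in which the ketone binds to the ring boron with the aryl group away from the catalyst and hydride is passed to the Re face, which gives the S carbinol as with other aryl methyl ketones under the R catalyst. Catecholborane at low temperature should neither hydroborate the electron-poor acrylate nor touch the esters.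

Step 7
Reactants: 11 methyl 2-[(2S,3S)-3-acetoxy-5-[(1S)-1-hydroxyethyl]-2,3-dihydro-1-benzofuran-2-yl]prop-2-enoate; 12 (E)-2-methylbut-2-enoyl chloride (tigloyl chloride)
Product: 13 methyl 2-[(2S,3S)-3-acetoxy-5-[(1S)-1-{[(E)-2-methylbut-2-enoyl]oxy}ethyl]-2,3-dihydro-1-benzofuran-2-yl]prop-2-enoate (target)
Conditions: 12 (1.5 equiv), pyridine (3 equiv), CH2Cl2, 0 °C to rt
Reagents that add atoms: none
Why: Acylation of a secondary alcohol by an acid chloride, in which the C1′–O bond is not broken, so the S configuration is kept, and the E (tigloyl) geometry is the stable one. Pyridine in place of a trialkylamine avoids vinylketene formation (deconjugation of the enoate) and elimination of the C3 acetate.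

## Compound list

1 | methyl propiolate | C#CC(=O)OC | starting material
2 | paraformaldehyde (written as formaldehyde) | C=O | starting material
3 | methyl (Z)-2-(hydroxymethyl)-3-iodoprop-2-enoate | COC(=O)/C(CO)=C\I | intermediate
4 | 5-acetyl-2-hydroxybenzaldehyde | CC(=O)c1ccc(O)c(C=O)c1 | starting material
5 | methyl (E)-3-(4-acetyl-2-formylphenoxy)-2-(hydroxymethyl)prop-2-enoate | COC(=O)/C(CO)=C/Oc1ccc(C(C)=O)cc1C=O | intermediate
6 | methyl (Z)-3-(4-acetyl-2-formylphenoxy)-2-(bromomethyl)prop-2-enoate | COC(=O)/C(CBr)=C/Oc1ccc(C(C)=O)cc1C=O | intermediate
7 | [(Z)-3-(4-acetyl-2-formylphenoxy)-2-(methoxycarbonyl)prop-2-enyl]chromium dichloride (trivalent chromium, ligand left out of the drawing) | COC(=O)/C(C[Cr](Cl)Cl)=C/Oc1ccc(C(C)=O)cc1C=O | intermediate (not isolated)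
8 | methyl 2-[(2S,3S)-5-acetyl-3-(trimethylsilyloxy)-2,3-dihydro-1-benzofuran-2-yl]prop-2-enoate | C=C(C(=O)OC)[C@@H]1Oc2ccc(C(C)=O)cc2[C@@H]1O[Si](C)(C)C | intermediate (not isolated)
9 | methyl 2-[(2S,3S)-5-acetyl-3-hydroxy-2,3-dihydro-1-benzofuran-2-yl]prop-2-enoate | C=C(C(=O)OC)[C@@H]1Oc2ccc(C(C)=O)cc2[C@@H]1O | intermediate
10 | methyl 2-[(2S,3S)-3-acetoxy-5-acetyl-2,3-dihydro-1-benzofuran-2-yl]prop-2-enoate | C=C(C(=O)OC)[C@@H]1Oc2ccc(C(C)=O)cc2[C@@H]1OC(C)=O | intermediate
11 | methyl 2-[(2S,3S)-3-acetoxy-5-[(1S)-1-hydroxyethyl]-2,3-dihydro-1-benzofuran-2-yl]prop-2-enoate | C=C(C(=O)OC)[C@@H]1Oc2ccc([C@H](C)O)cc2[C@@H]1OC(C)=O | intermediate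
12 | (E)-2-methylbut-2-enoyl chloride (tigloyl chloride) | C/C=C(\C)C(=O)Cl | starting material
13 | methyl 2-[(2S,3S)-3-acetoxy-5-[(1S)-1-{[(E)-2-methylbut-2-enoyl]oxy}ethyl]-2,3-dihydro-1-benzofuran-2-yl]prop-2-enoate | C=C(C(=O)OC)[C@@H]1Oc2ccc([C@H](C)OC(=O)/C(C)=C/C)cc2[C@@H]1OC(C)=O | target

## Step count and least certain steps

Total step count: 7. Longest linear sequence: 7 (1 → 3 → 5 → 6 → 9 → 10 → 11 → 13).

**Step 4 (key step).**
- Most likely failure: poor facial discrimination. The tether dictates how the formyl group sits in the ligand pocket, and this may differ from the intermolecular cases for which the ligand class was shaped.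
- Further risks:
  - a ligand-free background allylation on the manganese surface;
  - reductive dimerisation of the allyl bromide or pinacol coupling of the electron-poor aldehyde if the stationary concentration of 6 is too high;
  - attack of the chromium alkoxide on the cis ester before silylation.
- The cis outcome itself rests on geometry and is the safer part.
- Fallback (from 6, back at 10): catalyst control of the C–C bond formation is given up and only the geometric cis control is kept. Indium powder in THF/water (Barbier conditions) should close 6 through the same kind of cyclic transition state to the racemic cis alcohol. This is 9 together with its mirror image, methyl 2-[(2R,3R)-5-acetyl-3-hydroxy-2,3-dihydro-1-benzofuran-2-yl]prop-2-enoate F1. An acylative kinetic resolution with Candida antarctica lipase B and vinyl acetate in toluene is then expected to acetylate the enantiomer whose hydroxyl/aryl/alkyl arrangement matches that of the fast-reacting (R)-1-arylalkanols. That enantiomer is 9, so 10 is formed directly and F1 is left behind and separated.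

**Step 1.**
- Most likely failure: slow depolymerisation of 2. The iodoallenolate is then protonated instead of hydroxymethylated, or the product alcohol is consumed in formal (acetal) formation with excess formaldehyde.
- Fallback (from 4 and 1, back at 5): the aryl ether is made first and the CH2OH carbon is brought in by cross-coupling. The sequence is as follows.
  - N-Methylmorpholine-catalysed oxa-Michael addition of 4 to 1 in CH2Cl2 should give methyl (E)-3-(4-acetyl-2-formylphenoxy)prop-2-enoate F2.
  - Addition of Br2 at 0 °C gives methyl 2,3-dibromo-3-(4-acetyl-2-formylphenoxy)propanoate F3.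
  - Et3N added to the same flask removes HBr to give methyl (Z)-3-(4-acetyl-2-formylphenoxy)-2-bromoprop-2-enoate F4.
  - Stille coupling of F4 with (tributylstannyl)methanol (Pd(PPh3)4, dioxane, 90 °C) replaces bromine by CH2OH with retention of geometry and gives 5.

**Step 5.**
- Most likely failure: intramolecular transesterification of the free C3–OH onto the cis methyl ester during desilylation, handling or acetylation. The two groups are held close on the same face of ring B.
- A second risk is loss of acetic acid from the product on prolonged contact with base.
- Fallback (from 8, back at 10): the alcohol is never set free. The work-up of step 4 is made non-hydrolytic, 8 is isolated, and its silyl group is exchanged directly for acetyl with Ac2O and Bi(OTf)3 (1 mol %) in MeCN at 0 °C. This fallback makes no new compound (F0).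

**Step 6.**
- Most likely failure: addition of hydride or boron to the acrylate (1,4-reduction, or SN2′ opening of ring B), because O1 para to the ketone is a fair leaving group.
- A second risk is incomplete facial selectivity at the ketone.
- Fallback (from 10, back at 11): stereocontrol is moved from the reduction to a resolution.
  - Luche reduction (NaBH4, CeCl3·7H2O, MeOH, −40 °C) should give 11 together with its C1′ epimer, methyl 2-[(2S,3S)-3-acetoxy-5-[(1R)-1-hydroxyethyl]-2,3-dihydro-1-benzofuran-2-yl]prop-2-enoate F5.
  - Candida antarctica lipase B with vinyl acetate, which acylates (R)-1-arylethanols, should convert F5 into methyl 2-[(2S,3S)-3-acetoxy-5-[(1R)-1-acetoxyethyl]-2,3-dihydro-1-benzofuran-2-yl]prop-2-enoate F6.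
  - This leaves 11 untouched for separation.

## Further compounds

F1 | step 4 | methyl 2-[(2R,3R)-5-acetyl-3-hydroxy-2,3-dihydro-1-benzofuran-2-yl]prop-2-enoate | C=C(C(=O)OC)[C@H]1Oc2ccc(C(C)=O)cc2[C@H]1O
F2 | step 1 | methyl (E)-3-(4-acetyl-2-formylphenoxy)prop-2-enoate | COC(=O)/C=C/Oc1ccc(C(C)=O)cc1C=O
F3 | step 1 | methyl 2,3-dibromo-3-(4-acetyl-2-formylphenoxy)propanoate (mixture of diastereomers, racemic) | COC(=O)C(Br)C(Br)Oc1ccc(C(C)=O)cc1C=O
F4 | step 1 | methyl (Z)-3-(4-acetyl-2-formylphenoxy)-2-bromoprop-2-enoate | COC(=O)/C(Br)=C/Oc1ccc(C(C)=O)cc1C=O
F0 | step 5 | none | none
F5 | step 6 | methyl 2-[(2S,3S)-3-acetoxy-5-[(1R)-1-hydroxyethyl]-2,3-dihydro-1-benzofuran-2-yl]prop-2-enoate | C=C(C(=O)OC)[C@@H]1Oc2ccc([C@@H](C)O)cc2[C@@H]1OC(C)=O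
F6 | step 6 | methyl 2-[(2S,3S)-3-acetoxy-5-[(1R)-1-acetoxyethyl]-2,3-dihydro-1-benzofuran-2-yl]prop-2-enoate | C=C(C(=O)OC)[C@@H]1Oc2ccc([C@@H](C)OC(C)=O)cc2[C@@H]1OC(C)=O
A1 | alternative 1 | methyl 2-(5-acetyl-3-oxo-2,3-dihydro-1-benzofuran-2-yl)prop-2-enoate (racemic, C2 labile) | C=C(C(=O)OC)C1Oc2ccc(C(C)=O)cc2C1=O
A2 | alternative 1 | methyl (Z)-2-(5-acetyl-3-oxo-1-benzofuran-2(3H)-ylidene)propanoate | C/C(C(=O)OC)=C1/Oc2ccc(C(C)=O)cc2C1=O
A3 | alternative 2 | methyl 2-[(2S,3S)-3-(5-acetyl-2-hydroxyphenyl)oxiran-2-yl]prop-2-enoate | C=C(C(=O)OC)[C@@H]1O[C@H]1c1cc(C(C)=O)ccc1O
A4 | alternative 3 | methyl (E)-4-(5-acetyl-2-fluorophenyl)-2-methylidenebut-3-enoate | C=C(C(=O)OC)/C=C/c1cc(C(C)=O)ccc1F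
A5 | alternative 3 | (4S,5S)-5-(5-acetyl-2-fluorophenyl)-4-hydroxy-3-methylideneoxolan-2-one | C=C1[C@H](O)[C@H](c2cc(C(C)=O)ccc2F)OC1=O
A6 | alternative 3 | (3aS,8bS)-7-acetyl-3-methylidene-3a,8b-dihydrofuro[3,2-b][1]benzofuran-2(3H)-one | C=C1C(=O)O[C@H]2c3cc(C(C)=O)ccc3O[C@@H]12
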